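| flask | starting material | protic impurity | remark | time |
|---|---|---|---|---|
| epsilon | 0.10 M (in portions, 4) | 2 mM | the very flask that is asked about, followed so far; portions every 40 min |  |
| flask | 0.10 M (in portions, 4) | 2.00 mM | the portions of starting material follow each other after 40 min, the first at the start | 3.0 h |

epsilon run (percent of the starting material charged)

| time / min | starting material / % | intermediate A / % | product / % | intermediate B / % |
|---|---|---|---|---|
| 6.00 | 20.4 | 3.0 | 0.9 | 0 |
| 10.0 | 19.6 | 4.0 | 0 | 0 |
| 20.0 | 16.4 | 6.7 | 0 | 0.1 |
| 40.0 | 12.7 | 10.3 | 0.4 | 0.4 |
| 80.0 | 19.6 | 26.7 | 0.1 | 1.9 |

(standard deviation of a reading: 0.5 percentage points)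

- a reading or a percentage of product counts all its forms, free or not
- a reading at the moment of an addition is taken just before it
- percentages count the whole charge, also what has not yet gone in

- the species that holds most of what was charged as starting material, at 3.0 h (starting material / product / intermediate B / intermediate A)
- the largest share itself, whichever of these holds it, in percent of the starting material charged

- The protic impurity stands to the starting material as 2.00% of the charge, and the epsilon readings at 80.0 min sum to 1.7 percentage points less than the portions charged by then, close to that ratio; this toll is taken as lost, with the impurity as limiting reagent of the loss.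
- The decision for the next run is whether this flask, stopped at 3.0 h for intermediate A, may keep its protic impurity.
- Across the second interval, starting material in the epsilon run falls at a read 0.0164 min⁻¹, so my reckoning carries it through the later portions to 18.1% at 3.0 h.
- The open share, one minus the toll minus the starting material left, is 79.9%, to be divided among intermediate A, intermediate B and product.
- Intermediate B at 80.0 min, set against a straight ramp of intermediate A, reads 0.00178 min⁻¹.
- A ramp up to the open share leaves intermediate A 67.1%; that answer, put back as the ramp's end, gives 69.2%.
- The toll is far smaller than that share, so the flask stays as charged.
- The forecast says intermediate A at 65%, lower than my figure, and on the toll it says: “This matches the 2 mM impurity”.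

- The flask gives intermediate A at 67.9%, with quenched substrate at 2.00% and starting material at 19%, and intermediate A, intermediate B and product together hold 78.9% against the open share of 79.9%.

    starting material → intermediate A (k = 0.940 h⁻¹)
    starting material + protic impurity → quenched substrate (k = 1600 L mol⁻¹ h⁻¹)
    intermediate B → product (k = 0.0920 h⁻¹)
    crystals ⇌ product, rate k4*(cs4 - [product]) while solid is left; crystals form when [product] > cs4 (solubility = 3.00 mM, k = 54.0 h⁻¹)
    intermediate A → intermediate B (k = 0.110 h⁻¹)

- The neighbouring flask, charged with 8.00 mM of protic impurity, has a toll of 8.00%, an open share of 73.9% and, by the same ramp, intermediate A at 64.0%. At 3.0 h that flask holds quenched substrate at 8.00%, starting material at 18.8% and intermediate A at 63.4%.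

The runs stem from a simulated flask from invented constants; noise was put on by code.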